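The south-east flask is our one run, and elm stands next to it: the same cX, with cD at 0.50 M against 0.55 M. Oak is diluted, at cD 0.15 M and cX 0.150 M.

| flask | D | X | remark | time |
|---|---|---|---|---|
| south-east | 0.55 M | 0.475 M | run made earlier |  |
| elm | 0.50 M | 0.475 M |  | 2.5 h |
| oak | 0.15 M | 0.150 M |  | 2.5 h |

- south-east (time / min: L / %, D / %): 4.00: 3.9, 95.9; 10.0: 8.6, 90.3; 20.0: 14.9, 83.7; 30.0: 19.9, 77.7

(standard deviation of a reading: 0.5 percentage points)

* which of the two ends with the higher amount of L, in percent of the D charged ("neither" if they lie within 2 percentage points) (elm / oak / neither)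
* L at the end, in percent of the D charged, elm
* L at the end, in percent of the D charged, oak

- a reading of D is of its free form alone

We take L to form reversibly, D + X ⇌ L, and divide the back rate by the forward rate. Time drops out, leaving the quotient cL/(cD cX) over a ceiling. In south-east the apparent constant, net rate of L over cD cX, is 0.0202 M⁻¹ min⁻¹ over the first 10.0 min, at mean quotient 0.101 M⁻¹. It is lower, 0.0168 M⁻¹ min⁻¹, from 20.0 min to 30.0 min, at 0.585 M⁻¹. If we lay the whole slowdown on the back step, a line through both starts at 0.0209 M⁻¹ min⁻¹ and reaches zero at 3.00 M⁻¹: the ceiling quotient, or equilibrium constant. It is a reading, and scatter alone puts 14.1% on the late step of L.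

Our reckoning gives each charge a top L: south-east 42.2% and elm 43.6%, close neighbours. Oak's is lower, 25.2%, because dilution slows the two-body forward step more than the one-body back step. The time constants of approach are 54.9 min in elm and 86.0 min in oak, both shorter than 2.5 h. So we expect L of 40.7% in elm and 20.8% in oak, before any missing D, which read 2.4 percentage points in south-east at 30.0 min.

The forecast says elm, with L at 46% (39% to 53%) in elm and 26% (16% to 32%) in oak, and it reads “a mild slowdown, probably product inhibition or loss of reagent”. Both of its values are higher than ours.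

The flask gives L of 35.1% in elm and 20.6% in oak, so elm ends higher. Elm holds 11.8% of the D charged as E at the end, each E counted as two D, and oak 2.34%. The quotient at the end stands at 2.97 M⁻¹ in elm and 2.43 M⁻¹ in oak, against the 3.00 M⁻¹ we read. Elm's twin with cX at 0.81 M reaches L of 49.9%, at a quotient of 3.34 M⁻¹.

    D + L → E (k = 0.00480 M⁻¹ min⁻¹)
    D + X ⇌ Q (K = 4.80 M⁻¹, k = 0.00120 M⁻¹ min⁻¹)
    2 X → Z (k = 3.90 × 10⁻⁴ M⁻¹ min⁻¹)
    D + X ⇌ L (K = 3.70 M⁻¹, k = 0.0200 M⁻¹ min⁻¹)

The numbers in the tables were generated by integration with constants of no real substance; scatter was added.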